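# Design of a synthesis of cis-miyabenol C by two conjunctive cross-couplings of one alkenylboron building block

## The problem

cis-Miyabenol C (25) joins two trans-2,3-diaryl-2,3-dihydrobenzofurans through the single bond from C3 of unit 1 to C4' of ring B of unit 2, and ring A of unit 1 carries a Z-4-hydroxystyryl arm at C4. C3 and C3' are both aryl-crowded methine carbons, and because C3 bears two ortho-substituted rings (ring A and ring B), C3–C4' is the most congested bond in the molecule. There are four stereocenters, (2S,3S) in unit 1 and (2R,3R) in unit 2; within each ring the trans relation is the stable one, and C2 and C2' can be corrected through their 4-oxygenated benzylic cations. C3 and C3' are therefore the centres that must be set, and since they have opposite absolute sense and are too remote to steer each other, reagent control is needed twice. The fragile elements are the Z-stilbene (isomerised by light, acid or palladium hydrides), the benzylic C2–O1 and C2'–O1' bonds (which ionise in acid and can then be captured irreversibly by a neighbouring arene) and seven free phenols. The enabling feature is the C2'–C3' unit: C3' carries ring B and the 3,5-dihydroxyphenyl ring and C2' carries the 4-hydroxyphenyl ring and O1', which is the pattern an E-alkenylboron on ring B gives after aryl migration from boron to C2', aryl delivery from palladium to C3' and oxidation of the C–B bond. The same pattern recurs at C2–C3, with ring B as the aryl delivered by palladium. Rings A and B also share one substitution pattern (carbon at 3a, oxygen at 7a and 6, a leaving-group site at 4), so a single alkenylboron, 8, can serve both units.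

## Retrosynthesis

**Z-alkene and phenols (25 ⇒ 24 ⇒ 23).** No skeletal bond is cut. The Z-alkene is traced to the diarylalkyne 24 and the seven hydroxyls to the methyl ethers of 23. A Wittig route would give Z/E mixtures, and carrying a Z-stilbene through a Lewis-acid demethylation invites isomerisation and cation cyclisation. The alkyne has no ortho oxygen and is the more robust relay. The forward steps must cleave seven ethers without opening the furans for good, and must stop the hydrogenation at the alkene on a free polyphenol.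

**Styryl arm (23 ⇒ 21 + 22).** The C4–C(sp) bond is cut to aryl triflate 21 and commercial 4-ethynylanisole 22. A Suzuki coupling with a Z-alkenylboron would be one step shorter but would place the Z-alkene before the demethylation. The forward Sonogashira coupling has to engage a mono-ortho-substituted, electron-rich triflate.

**Furan of unit 1 (21 ⇒ 20 ⇒ 19 ⇒ 18).** The C2–O1 bond is cut to the 1,2,2-triarylethanol 19, and its hydroxyl to the C–B bond of 18. Closure through the 4-methoxybenzylic cation gives the trans ring whatever the configuration at C2. Ring A carries two equivalent methoxymethyl-protected oxygens: one closes the ring and the other emerges as the free C4 hydroxyl of 20, which becomes the triflate 21. No differentiation of the two oxygens and no separate borylation or halogenation is needed.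

**C3 and its aryl groups (18 ⇒ 13 + 17).** The C3–C4' and C2–aryl bonds are cut together, which removes both stereocenters of unit 1. A biaryl-type coupling to a benzofuran would lose C3 and leave an uncontrolled reduction, and an enolate arylation would leave C3 epimerisable. Only this cut lets a catalyst decide C3. The precursors are the complete unit 2 as triflate 17 and the lithium borate 13, the ate complex of alkenylboron 8. The forward reaction must override the stereocenters of 17, and it needs the ligand antipode opposite to the one used for unit 2.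

**Furan of unit 2 (17 ⇒ 16 ⇒ 15 ⇒ 14).** The same three operations (triflation, cation closure with loss of both acetals, C–B oxidation) lead back from 17 through phenol 16 and alcohol 15 to boronate 14.

**C3' and its aryl groups (14 ⇒ 13 + 10).** The C3'–aryl and C2'–aryl bonds are cut to the same borate 13 and 3,5-dimethoxyphenyl triflate 10. This is the less crowded of the two couplings and carries the strategy.

**Ate complex (13 ⇒ 8 + 12; 12 ⇒ 11).** The boron–aryl bond of 13 is cut to alkenylboron 8 and 4-methoxyphenyllithium 12, which comes from 4-bromoanisole 11 by halogen–lithium exchange. Making 13 in an operation of its own lets one preparation supply both couplings and lets the hydrocarbon by-products be stripped off before palladium is added.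

**Building blocks (8 ⇒ 4 + 6; 4 ⇒ 3 ⇒ 2 ⇒ 1; 6 ⇒ 5; 10 ⇒ 9).** The hindered diol 6 is chosen for boron because β-substituted alkenylboron ate complexes with small diols tend to transfer a group directly to palladium. Alkenylboron 8 comes from alkyne 4 by hydroboration with catecholborane through 7 and exchange of catechol for 6. Alkyne 4 comes from aldehyde 3 by one-carbon homologation, and 3 from 2,4,6-trimethoxybenzaldehyde 1 by chelation-controlled double demethylation to 2 and acetal protection. Diol 6 comes from acenaphthenequinone 5, and triflate 10 from 3,5-dimethoxyphenol 9.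

## Roads not taken

Alternative 1: Ring A is removed by cutting C3a–C7a and C4–C5. This leads to diynone A2, in which unit 2 is complete and acylated at C4', and the oxygenated silyloxydiene A3. In the forward step the ketone-activated triple bond of A2 takes up A3 in a Diels–Alder reaction, and elimination of the acetal methoxy group aromatises the adduct to the 2-hydroxybenzophenone A1.
- Merits: the diene fixes the oxygen pattern of ring A. The crowded C3–C4' bond exists beforehand as an unhindered acyl bond. The arylethynyl group for the Z-styryl arm is already in place.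
- Weak points: the step creates no stereocenter. C3 and C2 must then be raised from a benzophenone carbonyl with three ortho substituents, with only the distant C3' as substrate control. A2 is a doubly activated acceptor whose second triple bond can also react. A2 presupposes a finished, stereodefined unit 2.
- Comparison: this road is better at making the C3–C4' bond without a hindered metal-mediated coupling, and equal in its alkyne endgame. The chosen plan sets against it catalyst control of both C3 and C3' and the use of one building block twice.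

Alternative 2: The C3–C3a bond of unit 1 is traced to a 1,2-aryl shift, so the dihydrobenzofuran ester A4 comes from the chiral-pool (2S)-flavanone A5. In the forward step PhI(OAc)2 (trivalent iodine) with H2SO4 in trimethyl orthoformate makes the ring-A carbon of A5 migrate from the carbonyl carbon to C3, and the pyranone contracts to the trans furan ester A4.
- Merits: the step is well known on flavanones and is more secure than the key step chosen here. C2 comes from a cheap natural source.
- Weak points: (2S)-flavanones racemise by reversible opening to the chalcone under the base needed to protect the chelated hydroxyl. The stereocenter bought is C2, which is correctable anyway, and C3 follows only by thermodynamics. The C3 ester of A4 is not an aryl group, so ring B must be built from it or installed by a decarboxylative arylation at an epimerisable centre. Unit 2 is not addressed.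
- Comparison: this road wins on the reliability of its key step. The chosen plan sets against it direct formation of both C3–aryl bonds and a much shorter sequence.

Alternative 3: Ring B is removed by cutting C3a'–C7a', C4'–C5' and C6'–C7'. This leads to the ynol-ether diyne A7 and ethoxyethyne A8. In the forward step [Rh(cod)2]BF4 with BINAP cyclotrimerises A7 with A8 to A6, closing ring B and its furan together.
- Merits: every substituent of ring B is placed unambiguously. There is no cross-coupling at the crowded C3'. The silyl group at C4' is an ipso handle for the later union.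
- Weak points: both stereocenters must already be present in acyclic A7, which needs its own asymmetric synthesis. The secondary benzylic ynol ether of A7 is prone to thermal fragmentation to a ketene. The orientation in which A8 is taken up rests on steering by the silyl group. The union with unit 1 still needs a stereocontrolled C3–C4' bond.
- Comparison: this road is as convergent and gentler on sterics. The chosen plan sets against it that the stereocenters and three aryl–carbon connections arise in the same step from commercial arenes.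

Key step: step 8

Assumption: the (Rp,Rp) antipode of the ferrocenyl bisphosphine is taken to direct palladium to the alkene face that gives 14; if the sense proves opposite, the two antipodes are exchanged between steps 8 and 12.

Remark: borate 13 is moisture-sensitive and is used as a crude THF solution; step 7 is run on the scale that supplies both step 8 and step 12, or is repeated unchanged directly before step 12.

## Route

Step 1
Reactants: 1 2,4,6-trimethoxybenzaldehyde
Product: 2 2,6-dihydroxy-4-methoxybenzaldehyde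
Conditions: AlCl3 (3.5 equiv), CH2Cl2, 0 to 40 °C; aq. HCl
Reagents that add atoms: none
Why: Chelation-directed Lewis-acid ether cleavage: AlCl3 bridges the aldehyde oxygen and an ortho methoxy oxygen and chloride removes that methyl group, so both ortho ethers should fall while the unchelated para ether stays.

Step 2
Reactants: 2 2,6-dihydroxy-4-methoxybenzaldehyde
Product: 3 4-methoxy-2,6-bis(methoxymethoxy)benzaldehyde
Conditions: NaH (2.5 equiv), MOMCl (2.5 equiv), DMF, 0 to 25 °C
Reagents that add atoms: chloromethyl methyl ether (MOMCl), COCCl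
Why: Williamson-type O-alkylation; forming the sodium phenoxides breaks the hydrogen bonds to the aldehyde so that both hydroxyls react, and the acetals will tolerate the aryllithium and alkaline peroxide used later.

Step 3
Reactants: 3 4-methoxy-2,6-bis(methoxymethoxy)benzaldehyde
Product: 4 2-ethynyl-5-methoxy-1,3-bis(methoxymethoxy)benzene
Conditions: dimethyl (1-diazo-2-oxopropyl)phosphonate, K2CO3, MeOH, 0 to 25 °C
Reagents that add atoms: dimethyl (1-diazo-2-oxopropyl)phosphonate, COP(=O)(OC)C(=[N+]=[N-])C(C)=O
Why: Seyferth–Gilbert homologation in its Ohira–Bestmann form; the non-enolisable aldehyde should give the terminal alkyne through the diazoalkene and a 1,2-hydrogen shift under conditions that leave the acetals intact.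

Step 4
Reactants: 5 acenaphthenequinone
Product: 6 cis-1,2-dimethyl-1,2-dihydroacenaphthylene-1,2-diol
Conditions: AlMe3 (5 equiv), toluene, 0 to 25 °C; aq. potassium sodium tartrate
Reagents that add atoms: trimethylaluminium, C[Al](C)C
Why: Double 1,2-addition of methyl to the 1,2-diketone; the second methyl should enter on the face away from the bulky aluminium alkoxide, which gives the cis (meso) diol, the only isomer that can bridge one boron atom.

Step 5
Reactants: 4 2-ethynyl-5-methoxy-1,3-bis(methoxymethoxy)benzene, 6 cis-1,2-dimethyl-1,2-dihydroacenaphthylene-1,2-diol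
Product: 8 cis-1,2-dimethylacenaphthylene-1,2-diyl [(E)-2-[4-methoxy-2,6-bis(methoxymethoxy)phenyl]ethenyl]boronate, via catechol alkenylboronate 7 (not isolated)
Conditions: catecholborane (1.2 equiv), Cy2BH (10 mol %), THF, 25 °C; then 6, 25 °C
Reagents that add atoms: catecholborane, [H]B1Oc2ccccc2O1
Why: Dialkylborane-catalysed syn hydroboration of the terminal alkyne places boron on the terminal carbon and gives the E-alkenyl catechol ester, and the labile catechol is then displaced by the ditertiary diol in a transesterification.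

Step 6
Reactants: 9 3,5-dimethoxyphenol
Product: 10 3,5-dimethoxyphenyl trifluoromethanesulfonate
Conditions: Tf2O, pyridine, CH2Cl2, 0 °C
Reagents that add atoms: trifluoromethanesulfonic anhydride, O=S(=O)(OS(=O)(=O)C(F)(F)F)C(F)(F)F
Why: Standard O-sulfonylation of a phenol gives the aryl electrophile for the conjunctive coupling.

Step 7
Reactants: 8 cis-1,2-dimethylacenaphthylene-1,2-diyl [(E)-2-[4-methoxy-2,6-bis(methoxymethoxy)phenyl]ethenyl]boronate, 11 4-bromoanisole
Product: 13 lithium [(E)-2-[4-methoxy-2,6-bis(methoxymethoxy)phenyl]ethenyl](4-methoxyphenyl)borate of diol 6, via 4-methoxyphenyllithium 12 (not isolated)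
Conditions: 11, t-BuLi (2 equiv), THF, −78 °C; then 8, −78 to 25 °C; volatiles removed, residue redissolved in THF under argon
Reagents that add atoms: tert-butyllithium, [Li]C(C)(C)C
Why: Bromine–lithium exchange (the second equivalent of t-BuLi destroys the tert-butyl bromide) gives 12, which adds to the vacant p orbital on the boron of 8 to form the four-coordinate lithium borate; the methyl and methoxymethyl ethers are inert to the aryllithium at −78 °C, and evaporation removes the hydrocarbon by-products before the complex is carried on.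

Step 8
Reactants: 13 lithium [(E)-2-[4-methoxy-2,6-bis(methoxymethoxy)phenyl]ethenyl](4-methoxyphenyl)borate of diol 6, 10 3,5-dimethoxyphenyl trifluoromethanesulfonate
Product: 14 cis-1,2-dimethylacenaphthylene-1,2-diyl [(1S,2R)-2-(3,5-dimethoxyphenyl)-2-[4-methoxy-2,6-bis(methoxymethoxy)phenyl]-1-(4-methoxyphenyl)ethyl]boronate
Conditions: Pd(OAc)2 (3 mol %), (Rp,Rp)-1,1′-bis[bis(4-methoxy-3,5-dimethylphenyl)phosphino]-2,2′-bis[(S)-α-(dimethylamino)benzyl]ferrocene (MandyPhos ligand, 3.6 mol %), NaOTf, THF, 60 °C
Reagents that add atoms: none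
Why: Conjunctive cross-coupling: oxidative addition of 10 to zerovalent palladium (formed from Pd(OAc)2 and the bisphosphine) gives a cationic arylpalladium triflate (divalent palladium) that binds the electron-rich alkene of borate 13. A palladium-induced 1,2-metallate shift then moves the 4-methoxyphenyl group from boron to C2' anti to the metal as palladium bonds to C3', and C–C reductive elimination with retention joins C3' to the 3,5-dimethoxyphenyl ring. The closest known reaction type is the enantioselective Pd(OAc)2/MandyPhos conjunctive coupling of β-substituted alkenylboron ate complexes bearing this hindered diol with aryl triflates. No ring closes. C3' is set by the ligand, which decides the alkene face that palladium takes; C2' follows from the anti stereospecificity of the shift on the E-alkene and serves only as a relay. The step needs the conjunctive pathway to win over direct transmetalation (plain Suzuki–Miyaura products) and over β-hydride elimination: the bulky diol shields the boron-bound oxygens that mediate transmetalation, triflate and NaOTf keep palladium cationic and free of the bromide carried over from step 7, and the chelating bisphosphine favours reductive elimination. The three alkoxy groups of ring B make the alkene a strong donor, which should offset the steric cost of its two ortho substituents.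

Step 9
Reactants: 14 cis-1,2-dimethylacenaphthylene-1,2-diyl [(1S,2R)-2-(3,5-dimethoxyphenyl)-2-[4-methoxy-2,6-bis(methoxymethoxy)phenyl]-1-(4-methoxyphenyl)ethyl]boronate
Product: 15 (1S,2R)-2-(3,5-dimethoxyphenyl)-2-[4-methoxy-2,6-bis(methoxymethoxy)phenyl]-1-(4-methoxyphenyl)ethanol
Conditions: 30 % H2O2, 3 M NaOH, THF, 0 to 25 °C
Reagents that add atoms: hydrogen peroxide, OO
Why: Alkaline peroxide oxidation of the C–B bond, in which carbon migrates from boron to oxygen with retention; the acetals and aryl ethers are stable to base and the diol 6 is released for recovery.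

Step 10
Reactants: 15 (1S,2R)-2-(3,5-dimethoxyphenyl)-2-[4-methoxy-2,6-bis(methoxymethoxy)phenyl]-1-(4-methoxyphenyl)ethanol
Product: 16 (2R,3R)-3-(3,5-dimethoxyphenyl)-6-methoxy-2-(4-methoxyphenyl)-2,3-dihydrobenzofuran-4-ol
Conditions: HCl (1 M in MeOH), 25 to 50 °C
Reagents that add atoms: none
Why: Acid methanolysis of both acetals and ionisation of the 4-methoxybenzylic alcohol, followed by capture of the cation by an ortho phenol (5-exo SN1 etherification); the closure is reversible and places the C2' aryl trans to the C3' aryl, and because the two ortho oxygens are equivalent a single product with a free C4' hydroxyl should result.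

Step 11
Reactants: 16 (2R,3R)-3-(3,5-dimethoxyphenyl)-6-methoxy-2-(4-methoxyphenyl)-2,3-dihydrobenzofuran-4-ol
Product: 17 (2R,3R)-3-(3,5-dimethoxyphenyl)-6-methoxy-2-(4-methoxyphenyl)-2,3-dihydrobenzofuran-4-yl trifluoromethanesulfonate
Conditions: Tf2O, pyridine, CH2Cl2, 0 °C
Reagents that add atoms: trifluoromethanesulfonic anhydride, O=S(=O)(OS(=O)(=O)C(F)(F)F)C(F)(F)F
Why: O-Sulfonylation of the only free phenol turns C4' into the electrophilic site for the union with unit 1.

Step 12
Reactants: 13 lithium [(E)-2-[4-methoxy-2,6-bis(methoxymethoxy)phenyl]ethenyl](4-methoxyphenyl)borate of diol 6, 17 (2R,3R)-3-(3,5-dimethoxyphenyl)-6-methoxy-2-(4-methoxyphenyl)-2,3-dihydrobenzofuran-4-yl trifluoromethanesulfonate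
Product: 18 cis-1,2-dimethylacenaphthylene-1,2-diyl [(1R,2S)-2-[(2R,3R)-3-(3,5-dimethoxyphenyl)-6-methoxy-2-(4-methoxyphenyl)-2,3-dihydrobenzofuran-4-yl]-2-[4-methoxy-2,6-bis(methoxymethoxy)phenyl]-1-(4-methoxyphenyl)ethyl]boronate
Conditions: Pd(OAc)2 (5 mol %), (Sp,Sp)-1,1′-bis[bis(4-methoxy-3,5-dimethylphenyl)phosphino]-2,2′-bis[(R)-α-(dimethylamino)benzyl]ferrocene (MandyPhos ligand, 6 mol %), NaOTf, THF, 60 to 70 °C
Reagents that add atoms: none
Why: The same conjunctive cross-coupling of borate 13 with the mirror-image ligand: the arylpalladium triflate from 17 (divalent palladium) is delivered to C3 on the opposite alkene face while the 4-methoxyphenyl group shifts to C2 anti to it, so C3 is set by the catalyst and not by the distant stereocenters of 17.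

Step 13
Reactants: 18 cis-1,2-dimethylacenaphthylene-1,2-diyl [(1R,2S)-2-[(2R,3R)-3-(3,5-dimethoxyphenyl)-6-methoxy-2-(4-methoxyphenyl)-2,3-dihydrobenzofuran-4-yl]-2-[4-methoxy-2,6-bis(methoxymethoxy)phenyl]-1-(4-methoxyphenyl)ethyl]boronate
Product: 19 (1R,2S)-2-[(2R,3R)-3-(3,5-dimethoxyphenyl)-6-methoxy-2-(4-methoxyphenyl)-2,3-dihydrobenzofuran-4-yl]-2-[4-methoxy-2,6-bis(methoxymethoxy)phenyl]-1-(4-methoxyphenyl)ethanol
Conditions: 30 % H2O2, 3 M NaOH, THF, 0 to 25 °C
Reagents that add atoms: hydrogen peroxide, OO
Why: Stereoretentive alkaline peroxide oxidation of the secondary benzylic boronate, as in step 9.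

Step 14
Reactants: 19 (1R,2S)-2-[(2R,3R)-3-(3,5-dimethoxyphenyl)-6-methoxy-2-(4-methoxyphenyl)-2,3-dihydrobenzofuran-4-yl]-2-[4-methoxy-2,6-bis(methoxymethoxy)phenyl]-1-(4-methoxyphenyl)ethanol
Product: 20 (2S,3S)-3-[(2R,3R)-3-(3,5-dimethoxyphenyl)-6-methoxy-2-(4-methoxyphenyl)-2,3-dihydrobenzofuran-4-yl]-6-methoxy-2-(4-methoxyphenyl)-2,3-dihydrobenzofuran-4-ol
Conditions: HCl (1 M in MeOH), 25 °C, short reaction time
Reagents that add atoms: none
Why: The same acetal cleavage and 5-exo cation–phenol closure as in step 10 gives the trans ring of unit 1; mild acid and a short time are chosen so that oxygen capture of the C2 cation stays ahead of slower carbon capture by the 3,5-dimethoxyphenyl ring.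

Step 15
Reactants: 20 (2S,3S)-3-[(2R,3R)-3-(3,5-dimethoxyphenyl)-6-methoxy-2-(4-methoxyphenyl)-2,3-dihydrobenzofuran-4-yl]-6-methoxy-2-(4-methoxyphenyl)-2,3-dihydrobenzofuran-4-ol
Product: 21 (2S,3S)-3-[(2R,3R)-3-(3,5-dimethoxyphenyl)-6-methoxy-2-(4-methoxyphenyl)-2,3-dihydrobenzofuran-4-yl]-6-methoxy-2-(4-methoxyphenyl)-2,3-dihydrobenzofuran-4-yl trifluoromethanesulfonate
Conditions: Tf2O, pyridine, CH2Cl2, 0 °C
Reagents that add atoms: trifluoromethanesulfonic anhydride, O=S(=O)(OS(=O)(=O)C(F)(F)F)C(F)(F)F
Why: O-Sulfonylation of the single free phenol activates C4 of ring A for attachment of the two-carbon arm.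

Step 16
Reactants: 21 (2S,3S)-3-[(2R,3R)-3-(3,5-dimethoxyphenyl)-6-methoxy-2-(4-methoxyphenyl)-2,3-dihydrobenzofuran-4-yl]-6-methoxy-2-(4-methoxyphenyl)-2,3-dihydrobenzofuran-4-yl trifluoromethanesulfonate, 22 4-ethynylanisole
Product: 23 (2S,3S)-3-[(2R,3R)-3-(3,5-dimethoxyphenyl)-6-methoxy-2-(4-methoxyphenyl)-2,3-dihydrobenzofuran-4-yl]-6-methoxy-2-(4-methoxyphenyl)-4-[(4-methoxyphenyl)ethynyl]-2,3-dihydrobenzofuran
Conditions: Pd(PPh3)2Cl2 (5 mol %), CuI (10 mol %), Et3N, DMF, 70 °C
Reagents that add atoms: none
Why: Sonogashira coupling of an aryl triflate with a terminal alkyne; the triflate has one free ortho position and the sp-hybridised partner is sterically undemanding.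

Step 17
Reactants: 23 (2S,3S)-3-[(2R,3R)-3-(3,5-dimethoxyphenyl)-6-methoxy-2-(4-methoxyphenyl)-2,3-dihydrobenzofuran-4-yl]-6-methoxy-2-(4-methoxyphenyl)-4-[(4-methoxyphenyl)ethynyl]-2,3-dihydrobenzofuran
Product: 24 (2S,3S)-3-[(2R,3R)-3-(3,5-dihydroxyphenyl)-6-hydroxy-2-(4-hydroxyphenyl)-2,3-dihydrobenzofuran-4-yl]-2-(4-hydroxyphenyl)-4-[(4-hydroxyphenyl)ethynyl]-2,3-dihydrobenzofuran-6-ol
Conditions: BBr3 (12 equiv), CH2Cl2, −78 to 0 °C; MeOH, aq. NaHCO3
Reagents that add atoms: none
Why: Lewis-acid demethylation of aryl methyl ethers by boron complexation and bromide attack on methyl; the alkyne has no ortho oxygen to cyclise onto, and any reversible opening of a benzylic C–O bond should reclose to the trans ring.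

Step 18
Reactants: 24 (2S,3S)-3-[(2R,3R)-3-(3,5-dihydroxyphenyl)-6-hydroxy-2-(4-hydroxyphenyl)-2,3-dihydrobenzofuran-4-yl]-2-(4-hydroxyphenyl)-4-[(4-hydroxyphenyl)ethynyl]-2,3-dihydrobenzofuran-6-ol
Product: 25 cis-miyabenol C
Conditions: H2 (1 atm), Pd/CaCO3 poisoned with Pb(OAc)2 (Lindlar catalyst), quinoline, EtOAc/MeOH, 25 °C, dark
Reagents that add atoms: none
Why: Lindlar semihydrogenation delivers both hydrogens to one face of the alkyne on the poisoned palladium surface and should stop at the Z-alkene; neutral conditions and exclusion of light protect the cis-stilbene and the benzylic ethers.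

## Compound list

1 | 2,4,6-trimethoxybenzaldehyde | COc1cc(OC)c(C=O)c(OC)c1 | starting material
2 | 2,6-dihydroxy-4-methoxybenzaldehyde | COc1cc(O)c(C=O)c(O)c1 | intermediate
3 | 4-methoxy-2,6-bis(methoxymethoxy)benzaldehyde | COCOc1cc(OC)cc(OCOC)c1C=O | intermediate
4 | 2-ethynyl-5-methoxy-1,3-bis(methoxymethoxy)benzene | COCOc1cc(OC)cc(OCOC)c1C#C | intermediate
5 | acenaphthenequinone | O=C1C(=O)c2cccc3cccc1c23 | starting material
6 | cis-1,2-dimethyl-1,2-dihydroacenaphthylene-1,2-diol | C[C@]1(O)c2cccc3cccc(c23)[C@@]1(C)O | intermediate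
7 | 2-[(E)-2-[4-methoxy-2,6-bis(methoxymethoxy)phenyl]ethenyl]-1,3,2-benzodioxaborole | COCOc1cc(OC)cc(OCOC)c1/C=C/B1Oc2ccccc2O1 | intermediate (not isolated)
8 | cis-1,2-dimethylacenaphthylene-1,2-diyl [(E)-2-[4-methoxy-2,6-bis(methoxymethoxy)phenyl]ethenyl]boronate | COCOc1cc(OC)cc(OCOC)c1/C=C/B1O[C@@]2(C)c3cccc4cccc(c34)[C@@]2(C)O1 | intermediate
9 | 3,5-dimethoxyphenol | COc1cc(O)cc(OC)c1 | starting material
10 | 3,5-dimethoxyphenyl trifluoromethanesulfonate | COc1cc(OC)cc(OS(=O)(=O)C(F)(F)F)c1 | intermediate
11 | 4-bromoanisole | COc1ccc(Br)cc1 | starting material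
12 | 4-methoxyphenyllithium | [Li]c1ccc(OC)cc1 | intermediate (not isolated)
13 | lithium [(E)-2-[4-methoxy-2,6-bis(methoxymethoxy)phenyl]ethenyl](4-methoxyphenyl)borate of diol 6 (configuration at boron not defined) | [Li+].COCOc1cc(OC)cc(OCOC)c1/C=C/[B-]1(c2ccc(OC)cc2)O[C@@]2(C)c3cccc4cccc(c34)[C@@]2(C)O1 | intermediate
14 | cis-1,2-dimethylacenaphthylene-1,2-diyl [(1S,2R)-2-(3,5-dimethoxyphenyl)-2-[4-methoxy-2,6-bis(methoxymethoxy)phenyl]-1-(4-methoxyphenyl)ethyl]boronate | COCOc1cc(OC)cc(OCOC)c1[C@@H](c1cc(OC)cc(OC)c1)[C@@H](c1ccc(OC)cc1)B1O[C@@]2(C)c3cccc4cccc(c34)[C@@]2(C)O1 | intermediate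
15 | (1S,2R)-2-(3,5-dimethoxyphenyl)-2-[4-methoxy-2,6-bis(methoxymethoxy)phenyl]-1-(4-methoxyphenyl)ethanol | COCOc1cc(OC)cc(OCOC)c1[C@@H](c1cc(OC)cc(OC)c1)[C@@H](c1ccc(OC)cc1)O | intermediate
16 | (2R,3R)-3-(3,5-dimethoxyphenyl)-6-methoxy-2-(4-methoxyphenyl)-2,3-dihydrobenzofuran-4-ol | Oc1cc(OC)cc2c1[C@@H](c1cc(OC)cc(OC)c1)[C@H](c1ccc(OC)cc1)O2 | intermediate
17 | (2R,3R)-3-(3,5-dimethoxyphenyl)-6-methoxy-2-(4-methoxyphenyl)-2,3-dihydrobenzofuran-4-yl trifluoromethanesulfonate | FC(F)(F)S(=O)(=O)Oc1cc(OC)cc2c1[C@@H](c1cc(OC)cc(OC)c1)[C@H](c1ccc(OC)cc1)O2 | intermediate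
18 | cis-1,2-dimethylacenaphthylene-1,2-diyl [(1R,2S)-2-[(2R,3R)-3-(3,5-dimethoxyphenyl)-6-methoxy-2-(4-methoxyphenyl)-2,3-dihydrobenzofuran-4-yl]-2-[4-methoxy-2,6-bis(methoxymethoxy)phenyl]-1-(4-methoxyphenyl)ethyl]boronate | COCOc1cc(OC)cc(OCOC)c1[C@H](c1cc(OC)cc2c1[C@@H](c1cc(OC)cc(OC)c1)[C@H](c1ccc(OC)cc1)O2)[C@H](c1ccc(OC)cc1)B1O[C@@]2(C)c3cccc4cccc(c34)[C@@]2(C)O1 | intermediate
19 | (1R,2S)-2-[(2R,3R)-3-(3,5-dimethoxyphenyl)-6-methoxy-2-(4-methoxyphenyl)-2,3-dihydrobenzofuran-4-yl]-2-[4-methoxy-2,6-bis(methoxymethoxy)phenyl]-1-(4-methoxyphenyl)ethanol | COCOc1cc(OC)cc(OCOC)c1[C@H](c1cc(OC)cc2c1[C@@H](c1cc(OC)cc(OC)c1)[C@H](c1ccc(OC)cc1)O2)[C@H](c1ccc(OC)cc1)O | intermediate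
20 | (2S,3S)-3-[(2R,3R)-3-(3,5-dimethoxyphenyl)-6-methoxy-2-(4-methoxyphenyl)-2,3-dihydrobenzofuran-4-yl]-6-methoxy-2-(4-methoxyphenyl)-2,3-dihydrobenzofuran-4-ol | Oc1cc(OC)cc2c1[C@H](c1cc(OC)cc3c1[C@@H](c1cc(OC)cc(OC)c1)[C@H](c1ccc(OC)cc1)O3)[C@@H](c1ccc(OC)cc1)O2 | intermediate
21 | (2S,3S)-3-[(2R,3R)-3-(3,5-dimethoxyphenyl)-6-methoxy-2-(4-methoxyphenyl)-2,3-dihydrobenzofuran-4-yl]-6-methoxy-2-(4-methoxyphenyl)-2,3-dihydrobenzofuran-4-yl trifluoromethanesulfonate | FC(F)(F)S(=O)(=O)Oc1cc(OC)cc2c1[C@H](c1cc(OC)cc3c1[C@@H](c1cc(OC)cc(OC)c1)[C@H](c1ccc(OC)cc1)O3)[C@@H](c1ccc(OC)cc1)O2 | intermediate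
22 | 4-ethynylanisole | COc1ccc(C#C)cc1 | starting material
23 | (2S,3S)-3-[(2R,3R)-3-(3,5-dimethoxyphenyl)-6-methoxy-2-(4-methoxyphenyl)-2,3-dihydrobenzofuran-4-yl]-6-methoxy-2-(4-methoxyphenyl)-4-[(4-methoxyphenyl)ethynyl]-2,3-dihydrobenzofuran | COc1ccc(C#Cc2cc(OC)cc3c2[C@H](c2cc(OC)cc4c2[C@@H](c2cc(OC)cc(OC)c2)[C@H](c2ccc(OC)cc2)O4)[C@@H](c2ccc(OC)cc2)O3)cc1 | intermediate
24 | (2S,3S)-3-[(2R,3R)-3-(3,5-dihydroxyphenyl)-6-hydroxy-2-(4-hydroxyphenyl)-2,3-dihydrobenzofuran-4-yl]-2-(4-hydroxyphenyl)-4-[(4-hydroxyphenyl)ethynyl]-2,3-dihydrobenzofuran-6-ol | Oc1ccc(C#Cc2cc(O)cc3c2[C@H](c2cc(O)cc4c2[C@@H](c2cc(O)cc(O)c2)[C@H](c2ccc(O)cc2)O4)[C@@H](c2ccc(O)cc2)O3)cc1 | intermediate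
25 | cis-miyabenol C | Oc1ccc(/C=C\c2cc(O)cc3c2[C@H](c2cc(O)cc4c2[C@@H](c2cc(O)cc(O)c2)[C@H](c2ccc(O)cc2)O4)[C@@H](c2ccc(O)cc2)O3)cc1 | target

## Step count and least certain steps

Total step count: 18. Longest linear sequence: 16 steps (steps 1–3, 5 and 7–18).

**Step 8 (key step).** The borate 13 may hand its aryl or alkenyl group directly to palladium before palladium can bind the alkene, which is shielded by two ortho substituents; this transmetalation would give plain cross-coupling products. Facial selection may also be eroded, and β-hydride elimination after the shift is possible.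

Fallback: from aldehyde 3, C3' is set by a conjugate arylation instead. A Henry condensation of 3 with nitromethane gives 5-methoxy-1,3-bis(methoxymethoxy)-2-[(E)-2-nitroethenyl]benzene F1. [RhCl(C2H4)2]2 with a chiral diene ligand then adds commercial 3,5-dimethoxyphenylboronic acid to give (R)-2-[1-(3,5-dimethoxyphenyl)-2-nitroethyl]-5-methoxy-1,3-bis(methoxymethoxy)benzene F2. A buffered TiCl3 Nef reaction gives (R)-2-(3,5-dimethoxyphenyl)-2-[4-methoxy-2,6-bis(methoxymethoxy)phenyl]acetaldehyde F3, which is used at once at low temperature because its α-centre is enolisable. 4-Methoxyphenylmagnesium bromide at −78 °C gives 15 together with its C1 epimer, (1R,2R)-2-(3,5-dimethoxyphenyl)-2-[4-methoxy-2,6-bis(methoxymethoxy)phenyl]-1-(4-methoxyphenyl)ethanol F4. Both alcohols converge on 16 under the conditions of step 10, where the route is rejoined.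

**Step 12.** The same competition with direct transmetalation applies, made worse by slow oxidative addition of the hindered, electron-rich triflate 17 and by reductive elimination at a carbon that ends up with two ortho-substituted aryl groups. The ligand may also be mismatched with the stereocenters of 17, which would lower facial selectivity.

Fallback: from triflate 17, Miyaura borylation (B2pin2, Pd(dppf)Cl2, KOAc) gives (2R,3R)-3-(3,5-dimethoxyphenyl)-6-methoxy-2-(4-methoxyphenyl)-4-(4,4,5,5-tetramethyl-1,3,2-dioxaborolan-2-yl)-2,3-dihydrobenzofuran F5. F5 is added to the nitroalkene 5-methoxy-1,3-bis(methoxymethoxy)-2-[(E)-2-nitroethenyl]benzene F1 (from 3 and nitromethane) with [RhCl(C2H4)2]2 and the mirror-image diene to give 2-[(1S)-1-[(2R,3R)-3-(3,5-dimethoxyphenyl)-6-methoxy-2-(4-methoxyphenyl)-2,3-dihydrobenzofuran-4-yl]-2-nitroethyl]-5-methoxy-1,3-bis(methoxymethoxy)benzene F6. The TiCl3 Nef reaction gives (2S)-2-[(2R,3R)-3-(3,5-dimethoxyphenyl)-6-methoxy-2-(4-methoxyphenyl)-2,3-dihydrobenzofuran-4-yl]-2-[4-methoxy-2,6-bis(methoxymethoxy)phenyl]acetaldehyde F7. 4-Methoxyphenylmagnesium bromide gives 19 with its C1 epimer, (1S,2S)-2-[(2R,3R)-3-(3,5-dimethoxyphenyl)-6-methoxy-2-(4-methoxyphenyl)-2,3-dihydrobenzofuran-4-yl]-2-[4-methoxy-2,6-bis(methoxymethoxy)phenyl]-1-(4-methoxyphenyl)ethanol F8. Both close to 20 under the conditions of step 14, where the route is rejoined.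

**Step 17.** Under the Lewis acid the benzylic C2–O1 or C2'–O1' bond may ionise and the cation may be captured irreversibly by a neighbouring electron-rich ring instead of reclosing. Hydrogen bromide may also add to the electron-rich alkyne.

Fallback: from 23 the ether cleavage is changed from Lewis-acid activation of oxygen to SN2 attack on the methyl carbon. Sodium ethanethiolate in DMF at 130 °C works under basic conditions in which no benzylic cation can form, and gives 24 directly.

**Step 18.** The hydrogenation may run on to the saturated bridge, may give some E-alkene through palladium hydride isomerisation, or may stall because the polyphenol binds the catalyst surface and one alkyne terminus is hindered.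

Fallback: from triflate 21 the Z-alkene is brought in by cross-coupling instead of reduction. Hydroboration of 22 with pinacolborane under [Rh(cod)Cl]2/P(i-Pr)3/Et3N, which adds trans, gives 2-[(Z)-2-(4-methoxyphenyl)ethenyl]-4,4,5,5-tetramethyl-1,3,2-dioxaborolane F9. Suzuki–Miyaura coupling of F9 with 21 (Pd(PPh3)4, K3PO4) with retention of alkene geometry gives (2S,3S)-3-[(2R,3R)-3-(3,5-dimethoxyphenyl)-6-methoxy-2-(4-methoxyphenyl)-2,3-dihydrobenzofuran-4-yl]-6-methoxy-2-(4-methoxyphenyl)-4-[(Z)-2-(4-methoxyphenyl)ethenyl]-2,3-dihydrobenzofuran F10. Thiolate demethylation (sodium ethanethiolate, DMF) under non-acidic conditions then gives 25.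

**Step 5.** The boron Lewis acid may cleave a methoxymethyl acetal, the exchange of catechol for the hindered diol may stay incomplete, and the electron-rich alkenylboron may protodeboronate on purification.

Fallback: from aldehyde 3, a CrCl2/LiI-mediated boryl-olefination with Cl2CHB(pin) (Takai–Utimoto type) gives 2-[(E)-2-[4-methoxy-2,6-bis(methoxymethoxy)phenyl]ethenyl]-4,4,5,5-tetramethyl-1,3,2-dioxaborolane F11. KHF2 converts it into potassium [(E)-2-[4-methoxy-2,6-bis(methoxymethoxy)phenyl]ethenyl]trifluoroborate F12. Hydrolysis on silica gel gives [(E)-2-[4-methoxy-2,6-bis(methoxymethoxy)phenyl]ethenyl]boronic acid F13, which is condensed with 6 over MgSO4 to rejoin the route at 8.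

## Further compounds

F1 | step 8 | 5-methoxy-1,3-bis(methoxymethoxy)-2-[(E)-2-nitroethenyl]benzene | COCOc1cc(OC)cc(OCOC)c1/C=C/[N+](=O)[O-]
F2 | step 8 | (R)-2-[1-(3,5-dimethoxyphenyl)-2-nitroethyl]-5-methoxy-1,3-bis(methoxymethoxy)benzene | COCOc1cc(OC)cc(OCOC)c1[C@@H](c1cc(OC)cc(OC)c1)C[N+](=O)[O-]
F3 | step 8 | (R)-2-(3,5-dimethoxyphenyl)-2-[4-methoxy-2,6-bis(methoxymethoxy)phenyl]acetaldehyde | COCOc1cc(OC)cc(OCOC)c1[C@@H](c1cc(OC)cc(OC)c1)C=O
F4 | step 8 | (1R,2R)-2-(3,5-dimethoxyphenyl)-2-[4-methoxy-2,6-bis(methoxymethoxy)phenyl]-1-(4-methoxyphenyl)ethanol | COCOc1cc(OC)cc(OCOC)c1[C@@H](c1cc(OC)cc(OC)c1)[C@H](c1ccc(OC)cc1)O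
F5 | step 12 | (2R,3R)-3-(3,5-dimethoxyphenyl)-6-methoxy-2-(4-methoxyphenyl)-4-(4,4,5,5-tetramethyl-1,3,2-dioxaborolan-2-yl)-2,3-dihydrobenzofuran | CC1(C)OB(OC1(C)C)c1cc(OC)cc2c1[C@@H](c1cc(OC)cc(OC)c1)[C@H](c1ccc(OC)cc1)O2
F6 | step 12 | 2-[(1S)-1-[(2R,3R)-3-(3,5-dimethoxyphenyl)-6-methoxy-2-(4-methoxyphenyl)-2,3-dihydrobenzofuran-4-yl]-2-nitroethyl]-5-methoxy-1,3-bis(methoxymethoxy)benzene | COCOc1cc(OC)cc(OCOC)c1[C@H](c1cc(OC)cc2c1[C@@H](c1cc(OC)cc(OC)c1)[C@H](c1ccc(OC)cc1)O2)C[N+](=O)[O-]
F7 | step 12 | (2S)-2-[(2R,3R)-3-(3,5-dimethoxyphenyl)-6-methoxy-2-(4-methoxyphenyl)-2,3-dihydrobenzofuran-4-yl]-2-[4-methoxy-2,6-bis(methoxymethoxy)phenyl]acetaldehyde | COCOc1cc(OC)cc(OCOC)c1[C@H](c1cc(OC)cc2c1[C@@H](c1cc(OC)cc(OC)c1)[C@H](c1ccc(OC)cc1)O2)C=O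
F8 | step 12 | (1S,2S)-2-[(2R,3R)-3-(3,5-dimethoxyphenyl)-6-methoxy-2-(4-methoxyphenyl)-2,3-dihydrobenzofuran-4-yl]-2-[4-methoxy-2,6-bis(methoxymethoxy)phenyl]-1-(4-methoxyphenyl)ethanol | COCOc1cc(OC)cc(OCOC)c1[C@H](c1cc(OC)cc2c1[C@@H](c1cc(OC)cc(OC)c1)[C@H](c1ccc(OC)cc1)O2)[C@@H](c1ccc(OC)cc1)O
F0 | step 17 | none | none
F9 | step 18 | 2-[(Z)-2-(4-methoxyphenyl)ethenyl]-4,4,5,5-tetramethyl-1,3,2-dioxaborolane | COc1ccc(/C=C\B2OC(C)(C)C(C)(C)O2)cc1
F10 | step 18 | (2S,3S)-3-[(2R,3R)-3-(3,5-dimethoxyphenyl)-6-methoxy-2-(4-methoxyphenyl)-2,3-dihydrobenzofuran-4-yl]-6-methoxy-2-(4-methoxyphenyl)-4-[(Z)-2-(4-methoxyphenyl)ethenyl]-2,3-dihydrobenzofuran | COc1ccc(/C=C\c2cc(OC)cc3c2[C@H](c2cc(OC)cc4c2[C@@H](c2cc(OC)cc(OC)c2)[C@H](c2ccc(OC)cc2)O4)[C@@H](c2ccc(OC)cc2)O3)cc1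
F11 | step 5 | 2-[(E)-2-[4-methoxy-2,6-bis(methoxymethoxy)phenyl]ethenyl]-4,4,5,5-tetramethyl-1,3,2-dioxaborolane | COCOc1cc(OC)cc(OCOC)c1/C=C/B1OC(C)(C)C(C)(C)O1
F12 | step 5 | potassium [(E)-2-[4-methoxy-2,6-bis(methoxymethoxy)phenyl]ethenyl]trifluoroborate | [K+].COCOc1cc(OC)cc(OCOC)c1/C=C/[B-](F)(F)F
F13 | step 5 | [(E)-2-[4-methoxy-2,6-bis(methoxymethoxy)phenyl]ethenyl]boronic acid | COCOc1cc(OC)cc(OCOC)c1/C=C/B(O)O
A1 | alternative 1 | [2-hydroxy-4-methoxy-6-[(4-methoxyphenyl)ethynyl]phenyl][(2R,3R)-3-(3,5-dimethoxyphenyl)-6-methoxy-2-(4-methoxyphenyl)-2,3-dihydrobenzofuran-4-yl]methanone | COc1ccc(C#Cc2cc(OC)cc(O)c2C(=O)c2cc(OC)cc3c2[C@@H](c2cc(OC)cc(OC)c2)[C@H](c2ccc(OC)cc2)O3)cc1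
A2 | alternative 1 | 1-[(2R,3R)-3-(3,5-dimethoxyphenyl)-6-methoxy-2-(4-methoxyphenyl)-2,3-dihydrobenzofuran-4-yl]-5-(4-methoxyphenyl)penta-2,4-diyn-1-one | COc1ccc(C#CC#CC(=O)c2cc(OC)cc3c2[C@@H](c2cc(OC)cc(OC)c2)[C@H](c2ccc(OC)cc2)O3)cc1
A3 | alternative 1 | 1,3-dimethoxy-1-(trimethylsilyloxy)buta-1,3-diene | C=C(OC)C=C(OC)O[Si](C)(C)C
A4 | alternative 2 | methyl (2S,3S)-4-(benzyloxy)-6-methoxy-2-(4-methoxyphenyl)-2,3-dihydrobenzofuran-3-carboxylate | c1ccccc1COc1cc(OC)cc2c1[C@H](C(=O)OC)[C@@H](c1ccc(OC)cc1)O2
A5 | alternative 2 | (2S)-5-(benzyloxy)-7-methoxy-2-(4-methoxyphenyl)chroman-4-one | O=C1C[C@@H](c2ccc(OC)cc2)Oc2cc(OC)cc(OCc3ccccc3)c12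
A6 | alternative 3 | (2R,3R)-3-(3,5-dimethoxyphenyl)-6-ethoxy-2-(4-methoxyphenyl)-4-(trimethylsilyl)-2,3-dihydrobenzofuran | C[Si](C)(C)c1cc(OCC)cc2c1[C@@H](c1cc(OC)cc(OC)c1)[C@H](c1ccc(OC)cc1)O2
A7 | alternative 3 | [(3R,4R)-3-(3,5-dimethoxyphenyl)-4-(ethynyloxy)-4-(4-methoxyphenyl)but-1-yn-1-yl]trimethylsilane | C[Si](C)(C)C#C[C@@H](c1cc(OC)cc(OC)c1)[C@H](c1ccc(OC)cc1)OC#C
A8 | alternative 3 | ethoxyethyne | CCOC#C
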